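**Plan**

1. Retrosynthesis: cut C5–aryl first, giving an arylzinc bromide and the O1=C5 oxocarbenium ion of the tetrahydrofuran ring (masked as a C5 acetate); then C5–H back to a γ-lactone, the C3–H and C4–H bonds back to a butenolide, and C3–CH3, C4–C5 and C2–C3 back to MeMgBr, CO2, propyne and veratraldehyde.
2. Enabling feature: C5 is bonded to the ring oxygen O1, so a C5 acetate of either configuration ionises to one five-membered oxocarbenium ion. The C2 aryl, C3 methyl and C4 methyl groups are all cis, so only the opposite face of C5 is open, and that is the face the target needs (4,5-trans, 2,5-trans).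
3. Forward: C2–C3 by asymmetric alkynylation; ring closure by anti-carbomagnesiation, carboxylation and lactonisation (O1–C5); hydrogenation; reductive acetylation; C5 arylation that joins the two halves.
4. Stereochemistry: C2 from the Me2Zn/(S,S)-ProPhenol alkynylation; C3 and C4 relayed from C2 by syn hydrogenation anti to the aryl group; C5 from the ring substituents in the stereoconvergent oxocarbenium capture.

Key step: step 6

Assumption: (S,S)-ProPhenol is taken to deliver the alkynyl group to the Si face of the aryl aldehyde; if the sense of induction is the opposite, the (R,R) ligand is used with no other change.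

**Route**

Step 1
Reactants: 1 3,4-dimethoxybenzaldehyde; 2 propyne
Product: 4 (R)-1-(3,4-dimethoxyphenyl)but-2-yn-1-ol, via methyl(propynyl)zinc 3 (not isolated)
Conditions: Me2Zn (3 equiv), (S,S)-ProPhenol (10 mol %), Ph3P=O (20 mol %), 2 (3 equiv), toluene, 0 °C; then 1, 4 °C; aq NH4Cl
Reagents that add atoms: none
Why: Me2Zn/(S,S)-ProPhenol-catalysed enantioselective alkynylation of an aryl aldehyde, in which the alkynylzinc 3 formed in situ is delivered to the Si face of the carbonyl group inside the chiral bimetallic pocket, should set the benzylic carbinol centre as R (the future C2 of the target).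

Step 2
Reactants: 4 (R)-1-(3,4-dimethoxyphenyl)but-2-yn-1-ol
Product: 7 (R)-5-(3,4-dimethoxyphenyl)-3,4-dimethylfuran-2(5H)-one, via alkenylmagnesium alkoxide chelate 5 (not isolated), via hydroxy acid 6 (not isolated)
Conditions: MeMgBr (4 equiv), CuI (10 mol %), THF, 0 °C to reflux; then CO2 (gas), −20 °C to rt; then 1 M HCl, 0 °C to rt
Reagents that add atoms: methylmagnesium bromide (C[Mg]Br); carbon dioxide (O=C=O)
Why: Alkoxide-directed, CuI-catalysed anti-carbomagnesiation of a propargylic alcohol places the new methyl group on the alkyne carbon next to the carbinol and magnesium on the distal carbon cis to the carbinol (five-membered chelate 5), so carboxylation with retention of alkene geometry gives the Z hydroxy acid 6, which lactonises on mild acidification; no stereocentre is formed and the carbinol centre is untouched because the lactone only arises after the base has been quenched.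

Step 3
Reactants: 7 (R)-5-(3,4-dimethoxyphenyl)-3,4-dimethylfuran-2(5H)-one
Product: 8 (3S,4R,5S)-5-(3,4-dimethoxyphenyl)-3,4-dimethyldihydrofuran-2(3H)-one (all-cis)
Conditions: H2 (4 bar), 5% Rh/Al2O3, EtOAc, rt
Reagents that add atoms: none
Why: Heterogeneous syn hydrogenation of the tetrasubstituted butenolide alkene from the face opposite the C5 aryl group should give the all-cis lactone, setting both methyl-bearing centres from the single benzylic centre; Rh/Al2O3 is chosen over Pd/C to spare the benzylic, allylic C–O bond.

Step 4
Reactants: 8 (3S,4R,5S)-5-(3,4-dimethoxyphenyl)-3,4-dimethyldihydrofuran-2(3H)-one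
Product: 10 (3S,4R,5S)-5-(3,4-dimethoxyphenyl)-3,4-dimethyltetrahydrofuran-2-yl acetate (both anomers), via aluminium lactolate 9 (not isolated)
Conditions: i-Bu2AlH (1.2 equiv), CH2Cl2, −78 °C; then pyridine, DMAP, Ac2O, −78 to −20 °C; aq potassium sodium tartrate
Reagents that add atoms: acetic anhydride (CC(=O)OC(C)=O)
Why: One-pot reductive acetylation of a lactone, in which the tetrahedral aluminium lactolate 9 is stable at −78 °C and is acylated in situ, avoids any free hydroxy aldehyde, so the adjacent methyl-bearing centre cannot epimerise; the anomeric composition is of no consequence for step 6.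

Step 5
Reactants: 11 5-bromo-1,2,3-trimethoxybenzene
Product: 13 (3,4,5-trimethoxyphenyl)zinc bromide, via aryl Grignard reagent 12 (not isolated)
Conditions: Mg turnings, THF, 40 °C; then ZnBr2 (1.0 equiv), 0 °C to rt; used directly
Reagents that add atoms: zinc dibromide (Br[Zn]Br)
Why: Grignard formation followed by transmetalation with one equivalent of ZnBr2 should give a weakly basic arylzinc bromide that tolerates a Lewis acid and transfers its aryl group through the ipso carbon.

Step 6
Reactants: 10 (3S,4R,5S)-5-(3,4-dimethoxyphenyl)-3,4-dimethyltetrahydrofuran-2-yl acetate; 13 (3,4,5-trimethoxyphenyl)zinc bromide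
Product: 15 Ligraminol A [(2S,3R,4S,5S)-2-(3,4-dimethoxyphenyl)-3,4-dimethyl-5-(3,4,5-trimethoxyphenyl)tetrahydrofuran], via oxocarbenium ion 14 (not isolated)
Conditions: 13 (2 equiv; THF largely removed in vacuo, residue taken up in CH2Cl2), BF3·OEt2 (2.5 equiv), CH2Cl2, −78 to −40 °C; Et3N, then aq NH4Cl at −40 °C
Reagents that add atoms: none
Why: BF3·OEt2 ionises either anomer of acetate 10 to the same cyclic oxocarbenium ion 14 (O1=C5 of the five-membered ring), and arylzinc bromide 13 transfers its aryl group through the ipso carbon to C5, so the 3,4,5-trimethoxy pattern is fixed by the carbon–zinc bond and not by the directing effects that would send a Friedel–Crafts reaction of 1,2,3-trimethoxybenzene to the wrong ring position. The closest known reaction type is the Lewis acid-mediated C-arylation of lactol-derived acetates, halides or sulfones with arylzinc reagents, a C-glycosylation-type SN1 substitution. No ring is closed in this step. The one new stereocentre, C5, is under substrate control: the C4 methyl, the C3 methyl and the C2 aryl group all lie on one face of 14, so the aryl group should enter from the other face, trans to the C4 methyl and to the C2 aryl group (5S). The step needs facial selectivity at C5, which this all-cis triad secures whatever the anomeric composition of 10 (stereoconvergent), and ionisation of the exocyclic C5–OAc bond in preference to the benzylic C2–O1 bond, which lone-pair assistance from O1 at −78 °C secures. The cold Et3N quench keeps BF3 from epimerising the acid-labile 2,3-cis benzylic centre of the product.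

**Compound list**

1 | 3,4-dimethoxybenzaldehyde (veratraldehyde) | COc1ccc(C=O)cc1OC | starting material
2 | propyne | CC#C | starting material
3 | methyl(prop-1-yn-1-yl)zinc | C[Zn]C#CC | intermediate
4 | (R)-1-(3,4-dimethoxyphenyl)but-2-yn-1-ol | COc1ccc([C@H](C#CC)O)cc1OC | intermediate
5 | alkenylmagnesium alkoxide chelate [(5R)-5-(3,4-dimethoxyphenyl)-3,4-dimethyl-2,5-dihydro-1,2-oxamagnesole] | COc1ccc([C@H]2O[Mg]C(C)=C2C)cc1OC | intermediate
6 | (R,Z)-4-(3,4-dimethoxyphenyl)-4-hydroxy-2,3-dimethylbut-2-enoic acid | COc1ccc([C@@H](O)/C(C)=C(C)\C(=O)O)cc1OC | intermediate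
7 | (R)-5-(3,4-dimethoxyphenyl)-3,4-dimethylfuran-2(5H)-one | COc1ccc([C@H]2OC(=O)C(C)=C2C)cc1OC | intermediate
8 | (3S,4R,5S)-5-(3,4-dimethoxyphenyl)-3,4-dimethyldihydrofuran-2(3H)-one | COc1ccc([C@H]2OC(=O)[C@@H](C)[C@H]2C)cc1OC | intermediate
9 | diisobutylaluminium lactolate of 8 [O-(diisobutylalumanyl) (3S,4R,5S)-5-(3,4-dimethoxyphenyl)-3,4-dimethyltetrahydrofuran-2-olate] | COc1ccc([C@H]2OC(O[Al](CC(C)C)CC(C)C)[C@@H](C)[C@H]2C)cc1OC | intermediate
10 | (3S,4R,5S)-5-(3,4-dimethoxyphenyl)-3,4-dimethyltetrahydrofuran-2-yl acetate (both anomers) | COc1ccc([C@H]2OC(OC(C)=O)[C@@H](C)[C@H]2C)cc1OC | intermediate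
11 | 5-bromo-1,2,3-trimethoxybenzene | COc1cc(Br)cc(OC)c1OC | starting material
12 | (3,4,5-trimethoxyphenyl)magnesium bromide | COc1cc([Mg]Br)cc(OC)c1OC | intermediate
13 | (3,4,5-trimethoxyphenyl)zinc bromide | COc1cc([Zn]Br)cc(OC)c1OC | intermediate
14 | (2S,3R,4S)-2-(3,4-dimethoxyphenyl)-3,4-dimethyl-3,4-dihydro-2H-furan-1-ium (cyclic oxocarbenium ion) | COc1ccc([C@H]2[O+]=C[C@@H](C)[C@H]2C)cc1OC | intermediate
15 | Ligraminol A [(2S,3R,4S,5S)-2-(3,4-dimethoxyphenyl)-3,4-dimethyl-5-(3,4,5-trimethoxyphenyl)tetrahydrofuran] | COc1ccc([C@H]2O[C@H](c3cc(OC)c(OC)c(OC)c3)[C@@H](C)[C@H]2C)cc1OC | target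

**Step count**

Total steps: 6. Longest linear sequence: 5 steps (steps 1, 2, 3, 4 and 6); step 5 prepares the arylzinc partner.

**Steps most likely to fail**

Step 6. Aryl transfer from zinc to the oxocarbenium ion may be slower than loss of the C4 proton (elimination to the enol ether), or than Lewis acid-induced opening of the benzylic C2–O1 bond with loss of configuration at C2. The fallback sets out from acetate 10 and returns at target 15. Friedel–Crafts C-arylation of 10 with 2,6-dimethoxyphenol (BF3·OEt2, CH2Cl2, −78 °C) uses a far more nucleophilic arene; its free hydroxyl group directs substitution to the para position, both ortho positions being blocked by methoxy groups. Attack on the same open face of the oxocarbenium ion should give 4-[(2S,3S,4R,5S)-5-(3,4-dimethoxyphenyl)-3,4-dimethyltetrahydrofuran-2-yl]-2,6-dimethoxyphenol F1. O-Methylation of F1 (MeI, K2CO3, acetone, rt) then gives 15.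

Step 3. Hydrogenolysis of the benzylic, allylic lactone C–O bond, slow uptake of hydrogen by the tetrasubstituted alkene, or saturation of the electron-rich arene on Rh/Al2O3 may compete. The fallback sets out from butenolide 7 and returns at lactone 8. It replaces surface hydrogenation by CuH 1,4-hydrosilylation (Cu(OAc)2 5 mol %, 1,2-bis(diphenylphosphino)benzene, PhMe2SiH, toluene, rt). Hydride should add to the β-carbon anti to the aryl group and give the silyl ketene acetal {[(4R,5S)-5-(3,4-dimethoxyphenyl)-3,4-dimethyl-4,5-dihydrofuran-2-yl]oxy}dimethyl(phenyl)silane F2. Kinetic protonation of F2 (AcOH, wet THF, −78 °C) on the face opposite the two cis substituents should then place the α-methyl group cis and deliver 8.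

Step 2. The hindered, chelated alkenylmagnesium may take up CO2 sluggishly, so that protonation to the uncarboxylated allylic alcohol competes. The fallback sets out from alcohol 4 and returns at butenolide 7. The same carbomagnesiation to chelate 5 is quenched with I2 (THF, −78 to 0 °C; aq NH4Cl) to give (R,Z)-1-(3,4-dimethoxyphenyl)-3-iodo-2-methylbut-2-en-1-ol F3. Palladium-catalysed carbonylative lactonisation of F3 (CO 1 atm, PdCl2(PPh3)2 5 mol %, K2CO3, THF, 40 °C) then forms the acyl carbon–carbon bond and closes the ring to 7.

**Further compounds**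

F1 | step 6 | 4-[(2S,3S,4R,5S)-5-(3,4-dimethoxyphenyl)-3,4-dimethyltetrahydrofuran-2-yl]-2,6-dimethoxyphenol | COc1ccc([C@H]2O[C@H](c3cc(OC)c(O)c(OC)c3)[C@@H](C)[C@H]2C)cc1OC
F2 | step 3 | {[(4R,5S)-5-(3,4-dimethoxyphenyl)-3,4-dimethyl-4,5-dihydrofuran-2-yl]oxy}dimethyl(phenyl)silane | COc1ccc([C@H]2OC(O[Si](C)(C)c3ccccc3)=C(C)[C@H]2C)cc1OC
F3 | step 2 | (R,Z)-1-(3,4-dimethoxyphenyl)-3-iodo-2-methylbut-2-en-1-ol | COc1ccc([C@@H](O)/C(C)=C(C)\I)cc1OC
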